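**Plan**
- Retrosynthesis: the two silyl ethers are removed last. The 2,3-cis dihydrofuran ring of the benzofuran is cut at C2–C3 (carbenoid C–H insertion), then at the aryl–CH2CO2Me and ArO–CH2Ar bonds, which leads back to a bromophenol furofuran.
- The 3,7-dioxabicyclo[3.3.0]octane is cut at O3–C2 and O7–C6 to an open tetraol, and then at C1–C2 and C5–C6.
- Enabling feature: the bridgehead pair C1–C5 with its methylenes C8 and C4 is a masked butenolide (C1 = α-carbon, C5 = β-carbon, C8 = lactone carbonyl, C4 = γ-acetal carbon). The benzylic carbons C6 and C2 can therefore arrive as an acyl-anion equivalent and an aldehyde.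
- Forward: three-component Michael–aldol union (no ring), ketone unmasking and reduction, one-pot closure of both tetrahydrofuran rings, then O-benzylation, arylacetate installation, diazo transfer, closure of the dihydrofuran ring, reduction and desilylation.
- Stereochemistry: C1/C5 come from the (5R)-menthyloxy acetal, itself fixed by crystallisation with (−)-menthol. C2/C6 come from kinetic exo capture of benzylic cations. The cis-(2S,3S) dihydrobenzofuran comes from a catalyst-controlled, cis-selective dirhodium carbenoid C–H insertion.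

Key step: step 6

Assumption: the target SMILES is read as an exo,exo (1R,2S,5R,6S) furofuran carrying a 2,3-cis (2S,3S) dihydrobenzofuran, so the contra-thermodynamic cis ring is the goal; C1–C8 refer to the 3,7-dioxabicyclo[3.3.0]octane.

**Route**

Step 1
Reactants: 1 syringaldehyde
Product: 2 2-(4-hydroxy-3,5-dimethoxyphenyl)-1,3-dithiane
Conditions: HS(CH2)3SH, BF3·OEt2 (cat.), CH2Cl2, 0 °C to rt
Reagents that add atoms: propane-1,3-dithiol, SCCCS
Why: Lewis-acid dithioacetalisation of an aromatic aldehyde should proceed cleanly on the free phenol and provides the acidic C–H needed for the acyl-anion equivalent.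

Step 2
Reactants: 2 2-(4-hydroxy-3,5-dimethoxyphenyl)-1,3-dithiane
Product: 3 2-[3,5-dimethoxy-4-(triisopropylsilyloxy)phenyl]-1,3-dithiane
Conditions: TIPSCl, imidazole, DMF, rt to 40 °C
Reagents that add atoms: chlorotriisopropylsilane, CC(C)[Si](Cl)(C(C)C)C(C)C
Why: Imidazole-mediated O-silylation gives a hindered aryl silyl ether that should tolerate n-BuLi, hydride and dilute acid and is removable by fluoride at the end.

Step 3
Reactants: 4 furfural
Product: 5 5-hydroxy-2(5H)-furanone (racemic hemiacetal)
Conditions: O2, hν (visible), rose bengal disodium salt (C20H2Cl4I4Na2O5, cat.), MeOH, rt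
Reagents that add atoms: dioxygen, O=O
Why: Dye-sensitised singlet-oxygen [4+2] addition across the furan, followed by methanolytic loss of the formyl carbon as methyl formate, is the standard furan photooxygenation route to the γ-hydroxybutenolide.

Step 4
Reactants: 5 5-hydroxy-2(5H)-furanone, 6 (−)-menthol
Product: 7 (5R)-5-[(1R,2S,5R)-menthyloxy]-2(5H)-furanone
Conditions: p-toluenesulfonic acid monohydrate (cat.), toluene, reflux, Dean–Stark; crystallisation from petroleum ether, mother liquor re-equilibrated with the same acid and recrystallised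
Reagents that add atoms: none
Why: Acid-catalysed acetalisation of the cyclic hemiacetal gives both C5 epimers, which interconvert under acid while the (5R) diastereomer crystallises, so C5 is set by crystallisation-driven resolution with menthol as the source of chirality.

Step 5
Reactants: 8 5-bromovanillin
Product: 9 3-bromo-5-methoxy-4-(methoxymethoxy)benzaldehyde
Conditions: MOMCl, i-Pr2NEt, CH2Cl2, 0 °C to rt
Reagents that add atoms: chloromethyl methyl ether, COCCl
Why: Williamson-type acetal protection of the acidic phenol gives an ether that is stable to enolates, buffered mercury salts and hydride, and is designed to fall off in the later acid step.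

Step 6
Reactants: 3 2-[3,5-dimethoxy-4-(triisopropylsilyloxy)phenyl]-1,3-dithiane, 7 (5R)-5-menthyloxy-2(5H)-furanone, 9 3-bromo-5-methoxy-4-(methoxymethoxy)benzaldehyde
Product: 12 (3S,4R,5R)-3-[(3-bromo-5-methoxy-4-(methoxymethoxy)phenyl)(hydroxy)methyl]-4-{2-[3,5-dimethoxy-4-(triisopropylsilyloxy)phenyl]-1,3-dithian-2-yl}-5-menthyloxydihydrofuran-2(3H)-one (carbinol epimers), via lithiated dithiane 10 (not isolated), via lithium lactone enolate 11 (not isolated)
Conditions: 3 (slight excess), n-BuLi, THF, −30 °C; 7, −78 °C; 9, −78 °C; AcOH quench at −78 °C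
Reagents that add atoms: none
Why: n-BuLi removes the C2 proton of 3 to give the sulfur-stabilised benzylic carbanion 10, which adds 1,4 to the enoate of 7 (future C5–C6 bond) to give lithium enolate 11, and 11 is intercepted by aldehyde 9 in an aldol addition (future C1–C2 bond). The closest known reaction type is the tandem conjugate addition–aldol trapping of 2-aryl-2-lithio-1,3-dithianes on 2(5H)-furanones, including 5-alkoxybutenolides used as chiral templates. No ring is closed in this step. The β-stereocentre is controlled by the acetal carbon of 7, the bulky carbanion entering anti to the menthyloxy group, and the α-stereocentre by the new β-substituent, the aldehyde approaching the enolate face anti to the dithianyl group, so the 3,4-trans-4,5-trans lactone should result; the carbinol centre is uncontrolled and is carried as a mixture because it is ionised later. The step needs 1,4- over 1,2-addition, secured by the soft, hindered aryl dithianyl anion, and survival of the aryl bromide, secured by consuming all n-BuLi in the lithiation before 9 is introduced.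

Step 7
Reactants: 12 dithianyl lactone adduct
Product: 13 (3S,4R,5R)-3-[(3-bromo-5-methoxy-4-(methoxymethoxy)phenyl)(hydroxy)methyl]-4-[3,5-dimethoxy-4-(triisopropylsilyloxy)benzoyl]-5-menthyloxydihydrofuran-2(3H)-one (carbinol epimers)
Conditions: Hg(ClO4)2·3H2O, CaCO3, THF/H2O, 0 °C to rt
Reagents that add atoms: water, O
Why: Thiophilic divalent-mercury-assisted hydrolysis of the S,S-acetal under carbonate buffering should release the aryl ketone without touching the MOM ether, the silyl ether or the lactone acetal, and the all-trans lactone has no driving force to epimerise at C4.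

Step 8
Reactants: 13 keto lactone
Product: 14 (2R,3R)-2-[(3-bromo-5-methoxy-4-(methoxymethoxy)phenyl)(hydroxy)methyl]-3-{[3,5-dimethoxy-4-(triisopropylsilyloxy)phenyl](hydroxy)methyl}butane-1,4-diol (carbinol epimers)
Conditions: LiAlH4, THF, 0 °C to rt
Reagents that add atoms: none
Why: Hydride reduction converts the ketone into a carbinol and the lactone into a primary alcohol, and the released menthyl hemiacetal collapses and is reduced to the second CH2OH (future C4), so the auxiliary leaves as menthol while the two bridgehead carbons are untouched and the aryl bromide survives at or below room temperature.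

Step 9
Reactants: 14 tetraol
Product: 15 (1R,2S,5R,6S)-2-(3-bromo-4-hydroxy-5-methoxyphenyl)-6-[3,5-dimethoxy-4-(triisopropylsilyloxy)phenyl]-3,7-dioxabicyclo[3.3.0]octane
Conditions: HCl (3 M aq.), MeOH/THF, 0 °C to rt, quenched with NaHCO3 as soon as conversion is complete
Reagents that add atoms: none
Why: Acid hydrolysis of the MOM acetal frees the bromophenol, whose para-hydroxyl is needed to stabilise the cation on that ring; both benzylic carbinols then ionise and are captured by the primary hydroxyls in two SN1 cycloetherifications, each placing the aryl group trans to the neighbouring ring carbon, so both carbinol epimers should converge on the exo,exo C2/C6 configuration under kinetic control.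

Step 10
Reactants: 16 vanillin
Product: 17 3-methoxy-4-(triisopropylsilyloxy)benzaldehyde
Conditions: TIPSCl, imidazole, DMF, rt
Reagents that add atoms: chlorotriisopropylsilane, CC(C)[Si](Cl)(C(C)C)C(C)C
Why: Standard imidazole-mediated silylation of a phenol, chosen so that both phenols of the target end as the same fluoride-labile ether.

Step 11
Reactants: 17 3-methoxy-4-(triisopropylsilyloxy)benzaldehyde
Product: 18 [3-methoxy-4-(triisopropylsilyloxy)phenyl]methanol
Conditions: NaBH4, THF/EtOH, 0 °C
Reagents that add atoms: none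
Why: Borohydride reduction of an aromatic aldehyde at 0 °C should leave the bulky aryl silyl ether intact.

Step 12
Reactants: 15 bromophenol furofuran, 18 [3-methoxy-4-(triisopropylsilyloxy)phenyl]methanol
Product: 19 (1R,2S,5R,6S)-2-{3-bromo-5-methoxy-4-[3-methoxy-4-(triisopropylsilyloxy)benzyloxy]phenyl}-6-[3,5-dimethoxy-4-(triisopropylsilyloxy)phenyl]-3,7-dioxabicyclo[3.3.0]octane
Conditions: PPh3, DIAD, THF, 0 °C to rt
Reagents that add atoms: none
Why: Mitsunobu etherification suits the acidic, hindered bromophenol as pronucleophile and a primary benzylic alcohol as electrophile, and its neutral conditions avoid the base-induced desilylation that a Williamson alkylation would risk.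

Step 13
Reactants: 19 aryl bromide benzyl ether
Product: 20 methyl 2-{5-[(1R,2S,5R,6S)-6-(3,5-dimethoxy-4-triisopropylsilyloxyphenyl)-3,7-dioxabicyclo[3.3.0]oct-2-yl]-3-methoxy-2-[3-methoxy-4-(triisopropylsilyloxy)benzyloxy]phenyl}acetate
Conditions: BrZnCH2CO2Me, Pd2(dba)3 (cat.), 2-dicyclohexylphosphino-2′,4′,6′-triisopropylbiphenyl (cat.), THF, 60 °C
Reagents that add atoms: (2-methoxy-2-oxoethyl)zinc bromide, COC(=O)C[Zn]Br
Why: Negishi-type α-arylation of a Reformatsky reagent (oxidative addition of the ortho-alkoxy aryl bromide to zerovalent palladium, transmetalation of the zinc enolate, reductive elimination) installs the acetate unit under near-neutral conditions that silyl ethers and the cyclic benzylic ethers should tolerate.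

Step 14
Reactants: 20 methyl arylacetate
Product: 21 methyl 2-diazo-2-aryl acetate (diazo derivative of 20)
Conditions: 4-acetamidobenzenesulfonyl azide (p-ABSA), DBU, MeCN (dry), 0 °C to rt
Reagents that add atoms: 4-acetamidobenzenesulfonyl azide, CC(=O)Nc1ccc(cc1)S(=O)(=O)N=[N+]=[N-]
Why: Regitz diazo transfer to the DBU-generated arylacetate enolate is the standard entry to donor/acceptor aryldiazoacetates, and dry conditions keep the aryl silyl ethers intact.

Step 15
Reactants: 21 methyl aryldiazoacetate
Product: 22 methyl (2S,3R)-cis-2-[3-methoxy-4-(triisopropylsilyloxy)phenyl]-7-methoxy-5-[(1R,2S,5R,6S)-6-(3,5-dimethoxy-4-triisopropylsilyloxyphenyl)-3,7-dioxabicyclo[3.3.0]oct-2-yl]-2,3-dihydrobenzofuran-3-carboxylate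
Conditions: Rh2(R-PTTL)4 (dirhodium tetrakis[N-phthaloyl-(R)-tert-leucinate], 2 mol %), toluene, −60 °C
Reagents that add atoms: none
Why: Intramolecular 1,5 C–H insertion of the dirhodium donor/acceptor carbenoid into the ether-activated benzylic C–H closes the dihydrofuran ring (C3–C2 bond) with loss of N2; phthalimido-carboxylate catalysts of this family are expected to give the cis product kinetically and to select the enantiotopic hydrogen, the R antipode being chosen for the 2S series by analogy with simpler benzyl aryl ethers (its mirror image would be used should the sense prove opposite).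

Step 16
Reactants: 22 cis ester
Product: 23 {(2S,3S)-cis-2-[3-methoxy-4-(triisopropylsilyloxy)phenyl]-7-methoxy-5-[(1R,2S,5R,6S)-6-(3,5-dimethoxy-4-triisopropylsilyloxyphenyl)-3,7-dioxabicyclo[3.3.0]oct-2-yl]-2,3-dihydrobenzofuran-3-yl}methanol
Conditions: LiAlH4, THF, −40 to 0 °C
Reagents that add atoms: none
Why: Hydride reduction of the ester at low temperature should outpace enolisation, so the cis relationship is retained (the C3 descriptor changes from R to S only through the priority change from CO2Me to CH2OH).

Step 17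
Reactants: 23 bis-silyl ether
Product: 24 target, (2S,3S)-cis-2-(4-hydroxy-3-methoxyphenyl)-3-(hydroxymethyl)-7-methoxy-5-[(1R,2S,5R,6S)-6-(4-hydroxy-3,5-dimethoxyphenyl)-3,7-dioxabicyclo[3.3.0]oct-2-yl]-2,3-dihydrobenzofuran
Conditions: TBAF, AcOH (1:1), THF, 0 °C
Reagents that add atoms: none
Why: Fluoride-mediated cleavage of both aryl silyl ethers, buffered with acetic acid so that no free phenoxide can open the cis-dihydrobenzofuran through a quinone methide and epimerise C2.

**Compound list**

1 | syringaldehyde | COc1cc(C=O)cc(OC)c1O | starting material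
2 | 2-(4-hydroxy-3,5-dimethoxyphenyl)-1,3-dithiane | COc1cc(C2SCCCS2)cc(OC)c1O | intermediate
3 | 2-[3,5-dimethoxy-4-(triisopropylsilyloxy)phenyl]-1,3-dithiane | COc1cc(C2SCCCS2)cc(OC)c1O[Si](C(C)C)(C(C)C)C(C)C | intermediate
4 | furfural | O=Cc1ccco1 | starting material
5 | 5-hydroxy-2(5H)-furanone (racemic) | O=C1C=CC(O)O1 | intermediate
6 | (−)-menthol, (1R,2S,5R) | CC(C)[C@@H]1CC[C@@H](C)C[C@H]1O | starting material
7 | (5R)-5-[(1R,2S,5R)-menthyloxy]-2(5H)-furanone | O=C1C=C[C@H](O[C@@H]2C[C@H](C)CC[C@H]2C(C)C)O1 | intermediate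
8 | 5-bromovanillin | COc1cc(C=O)cc(Br)c1O | starting material
9 | 3-bromo-5-methoxy-4-(methoxymethoxy)benzaldehyde | COc1cc(C=O)cc(Br)c1OCOC | intermediate
10 | 2-lithio-2-[3,5-dimethoxy-4-(triisopropylsilyloxy)phenyl]-1,3-dithiane | COc1cc(C2([Li])SCCCS2)cc(OC)c1O[Si](C(C)C)(C(C)C)C(C)C | intermediate
11 | lithium enolate of (4R,5R)-4-(2-aryl-1,3-dithian-2-yl)-5-menthyloxydihydrofuran-2(3H)-one | [Li]OC1=C[C@@H](C2(c3cc(OC)c(O[Si](C(C)C)(C(C)C)C(C)C)c(OC)c3)SCCCS2)[C@H](O[C@@H]2C[C@H](C)CC[C@H]2C(C)C)O1 | intermediate
12 | (3S,4R,5R) dithianyl lactone aldol adduct, carbinol epimers | O=C1O[C@@H](O[C@@H]2C[C@H](C)CC[C@H]2C(C)C)[C@H](C3(c4cc(OC)c(O[Si](C(C)C)(C(C)C)C(C)C)c(OC)c4)SCCCS3)[C@H]1C(O)c1cc(OC)c(OCOC)c(Br)c1 | intermediate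
13 | (3S,4R,5R) 4-aroyl lactone, carbinol epimers | O=C1O[C@@H](O[C@@H]2C[C@H](C)CC[C@H]2C(C)C)[C@H](C(=O)c2cc(OC)c(O[Si](C(C)C)(C(C)C)C(C)C)c(OC)c2)[C@H]1C(O)c1cc(OC)c(OCOC)c(Br)c1 | intermediate
14 | (2R,3R) tetraol, carbinol epimers | OC[C@H](C(O)c1cc(OC)c(O[Si](C(C)C)(C(C)C)C(C)C)c(OC)c1)[C@H](CO)C(O)c1cc(OC)c(OCOC)c(Br)c1 | intermediate
15 | (1R,2S,5R,6S)-2-(3-bromo-4-hydroxy-5-methoxyphenyl)-6-[3,5-dimethoxy-4-(triisopropylsilyloxy)phenyl]-3,7-dioxabicyclo[3.3.0]octane | COc1cc([C@H]2OC[C@H]3[C@@H]2CO[C@@H]3c2cc(OC)c(O[Si](C(C)C)(C(C)C)C(C)C)c(OC)c2)cc(Br)c1O | intermediate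
16 | vanillin | COc1cc(C=O)ccc1O | starting material
17 | 3-methoxy-4-(triisopropylsilyloxy)benzaldehyde | COc1cc(C=O)ccc1O[Si](C(C)C)(C(C)C)C(C)C | intermediate
18 | [3-methoxy-4-(triisopropylsilyloxy)phenyl]methanol | COc1cc(CO)ccc1O[Si](C(C)C)(C(C)C)C(C)C | intermediate
19 | O-[3-methoxy-4-(triisopropylsilyloxy)benzyl] ether of 15 | COc1cc([C@H]2OC[C@H]3[C@@H]2CO[C@@H]3c2cc(OC)c(O[Si](C(C)C)(C(C)C)C(C)C)c(OC)c2)cc(Br)c1OCc1ccc(O[Si](C(C)C)(C(C)C)C(C)C)c(OC)c1 | intermediate
20 | methyl arylacetate (CH2CO2Me in place of Br in 19) | COc1cc([C@H]2OC[C@H]3[C@@H]2CO[C@@H]3c2cc(OC)c(O[Si](C(C)C)(C(C)C)C(C)C)c(OC)c2)cc(CC(=O)OC)c1OCc1ccc(O[Si](C(C)C)(C(C)C)C(C)C)c(OC)c1 | intermediate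
21 | methyl aryldiazoacetate | COc1cc([C@H]2OC[C@H]3[C@@H]2CO[C@@H]3c2cc(OC)c(O[Si](C(C)C)(C(C)C)C(C)C)c(OC)c2)cc(C(=[N+]=[N-])C(=O)OC)c1OCc1ccc(O[Si](C(C)C)(C(C)C)C(C)C)c(OC)c1 | intermediate
22 | methyl (2S,3R)-cis-2-aryl-2,3-dihydrobenzofuran-3-carboxylate, bis-TIPS | COc1cc([C@H]2Oc3c(OC)cc([C@H]4OC[C@H]5[C@@H]4CO[C@@H]5c4cc(OC)c(O[Si](C(C)C)(C(C)C)C(C)C)c(OC)c4)cc3[C@H]2C(=O)OC)ccc1O[Si](C(C)C)(C(C)C)C(C)C | intermediate
23 | (2S,3S)-cis 3-hydroxymethyl dihydrobenzofuran, bis-TIPS ether of the target | COc1cc([C@H]2Oc3c(OC)cc([C@H]4OC[C@H]5[C@@H]4CO[C@@H]5c4cc(OC)c(O[Si](C(C)C)(C(C)C)C(C)C)c(OC)c4)cc3[C@H]2CO)ccc1O[Si](C(C)C)(C(C)C)C(C)C | intermediate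
24 | CNP0126146.1 | COc1cc([C@H]2Oc3c(OC)cc([C@H]4OC[C@H]5[C@@H]4CO[C@@H]5c4cc(OC)c(O)c(OC)c4)cc3[C@H]2CO)ccc1O | target

**Step count**

Total: 17 steps. Longest linear sequence: 12 steps (steps 1, 2, 6, 7, 8, 9, 12, 13, 14, 15, 16, 17).

**Steps most likely to fail**

Step 9. The acid strength and time needed to hydrolyse the MOM acetal and ionise the hindered silyloxy-dimethoxyphenyl carbinol may also re-ionise the finished rings. Exo and endo aryl isomers of furofurans lie close in energy, so this would erode the kinetic exo selectivity at C2 and C6; reversible diversion into a 2,5-diaryltetrahydrofuran could also slow the closure. The fallback separates deprotection from ring closure and sets out from 13. The MOM ether is removed under non-protic conditions (TMSOTf, 2,2′-bipyridyl, CH2Cl2, 0 °C, then water; the carbinol is silylated transiently) to give the phenolic keto lactone F1. LiAlH4 reduction then gives the phenolic tetraol F2. With the para-hydroxyl already free, both closures should proceed with a catalytic amount of 10-camphorsulfonic acid in THF/CH2Cl2 at 0 °C for a short time, and the route is rejoined at 15.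

Step 15. Facial selection by the catalyst could be weakened by the large, remote substituents or by a mismatch with the enantiopure furofuran, and cis selectivity could be lost by epimerisation of the acidic C3–H on handling. The fallback abandons catalyst control and sets out from 21. Decomposition with the achiral carboxylate Rh2(OAc)4 in CH2Cl2 gives the dihydrobenzofuran ester stereoisomer mixture F3. The mixture is converted into its ester enolate with LDA at −78 °C and protonated kinetically with 2,6-di-tert-butylphenol from the face opposite the C2 aryl group, which should turn every C2 epimer into its cis form. The two cis esters are diastereomers because of the furofuran, so the unwanted (2R,3S) cis diastereomer F4 is removed by chromatography and the route is rejoined at 22.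

Step 13. Oxidative addition into the electron-rich, ortho-alkoxy aryl bromide may be slow, so that protodebromination or self-condensation of the zinc enolate competes. The fallback replaces cross-coupling by halogen–metal exchange and sets out from 19. Bromine–lithium exchange (n-BuLi, THF, −78 °C) and inverse addition to dimethyl oxalate give the methyl arylglyoxylate F5. Condensation with p-toluenesulfonyl hydrazide gives the tosylhydrazone F6. Treatment with DBU in CH2Cl2 (Bamford–Stevens-type elimination of sulfinate) gives the diazo ester directly, and the route is rejoined at 21, bypassing 20.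

**Further compounds**

F1 | step 9 | phenolic keto lactone (13 without MOM) | O=C1O[C@@H](O[C@@H]2C[C@H](C)CC[C@H]2C(C)C)[C@H](C(=O)c2cc(OC)c(O[Si](C(C)C)(C(C)C)C(C)C)c(OC)c2)[C@H]1C(O)c1cc(OC)c(O)c(Br)c1
F2 | step 9 | phenolic tetraol (14 without MOM) | OC[C@H](C(O)c1cc(OC)c(O[Si](C(C)C)(C(C)C)C(C)C)c(OC)c1)[C@H](CO)C(O)c1cc(OC)c(O)c(Br)c1
F3 | step 15 | dihydrobenzofuran ester, mixture of C2/C3 stereoisomers | COc1cc(C2Oc3c(OC)cc([C@H]4OC[C@H]5[C@@H]4CO[C@@H]5c4cc(OC)c(O[Si](C(C)C)(C(C)C)C(C)C)c(OC)c4)cc3C2C(=O)OC)ccc1O[Si](C(C)C)(C(C)C)C(C)C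
F4 | step 15 | (2R,3S)-cis diastereomer of 22 | COc1cc([C@@H]2Oc3c(OC)cc([C@H]4OC[C@H]5[C@@H]4CO[C@@H]5c4cc(OC)c(O[Si](C(C)C)(C(C)C)C(C)C)c(OC)c4)cc3[C@@H]2C(=O)OC)ccc1O[Si](C(C)C)(C(C)C)C(C)C
F5 | step 13 | methyl arylglyoxylate (COCO2Me in place of Br in 19) | COc1cc([C@H]2OC[C@H]3[C@@H]2CO[C@@H]3c2cc(OC)c(O[Si](C(C)C)(C(C)C)C(C)C)c(OC)c2)cc(C(=O)C(=O)OC)c1OCc1ccc(O[Si](C(C)C)(C(C)C)C(C)C)c(OC)c1
F6 | step 13 | tosylhydrazone of F5 | COc1cc([C@H]2OC[C@H]3[C@@H]2CO[C@@H]3c2cc(OC)c(O[Si](C(C)C)(C(C)C)C(C)C)c(OC)c2)cc(C(=NNS(=O)(=O)c2ccc(C)cc2)C(=O)OC)c1OCc1ccc(O[Si](C(C)C)(C(C)C)C(C)C)c(OC)c1
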